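The quinone ring is cut into a two-carbon and a four-carbon piece. Numbering the ring so that C1 is the carbonyl lying between C2 (OMe) and C6 (side chain) and C4 is the other carbonyl, the oxygens at C2 and C4 are meta-related and come from a 1,3-dioxygenated butadiene spanning C2–C5, while C1 and C6 derive from an alkynyl methyl ketone whose acetyl substituent is a masked C1 oxygen. One thermal [4+2] benzannulation forges C1–C2 and C5–C6 and, after loss of methanol, delivers the fully substituted benzene ring with defined regiochemistry. The precursor, (R)-homopropargylic acetate 10, already holds the stereocentre, the acetate and the ynone; its partner is silyloxy ketene-acetal diene 16.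

Key step: step 10

Remark: the carbinol carbon of the butynol unit in 6 to 9 is racemic or epimeric and is drawn without configuration, since step 6 turns it into the ketone carbon.

Step 1
Reactants: 1 (R)-epichlorohydrin [(R)-2-(chloromethyl)oxirane]; 2 decylmagnesium bromide
Product: 4 (R)-2-undecyloxirane, via (R)-1-chlorotridecan-2-ol 3 (not isolated)
Conditions: CuI (5 mol%), THF, −40 to −20 °C; then NaOH (5 M aq), 20 °C
Reagents that add atoms: none
Why: Copper-catalysed Grignard opening of the epoxide at its CH2 carbon followed by base-induced Williamson-type closure of the chlorohydrin is the standard homologation of epichlorohydrin to a terminal epoxide, and because no bond to the carbinol carbon is broken the (R) centre of 1 becomes the (R) centre of 4.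

Step 2
Reactants: 5 but-3-yn-2-ol (racemic)
Product: 6 tert-butyl(but-3-yn-2-yloxy)dimethylsilane (racemic)
Conditions: TBSCl, imidazole, CH2Cl2, 0 to 20 °C
Reagents that add atoms: tert-butyldimethylsilyl chloride, CC(C)(C)[Si](C)(C)Cl
Why: Imidazole-promoted O-silylation of the secondary propargylic alcohol gives a silyl ether that tolerates acetylide formation and BF3·OEt2 at low temperature.

Step 3
Reactants: 6 tert-butyl(but-3-yn-2-yloxy)dimethylsilane; 4 (R)-2-undecyloxirane
Product: 7 (6R)-2-[(tert-butyldimethylsilyl)oxy]heptadec-3-yn-6-ol (both C2 epimers)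
Conditions: n-BuLi, THF, −78 °C; BF3·OEt2; then 4, −78 °C; NH4Cl (aq)
Reagents that add atoms: none
Why: In this Yamaguchi–Hirao alkynylation the lithium acetylide of 6, activated by BF3·OEt2, opens the terminal epoxide by SN2 attack at the CH2 carbon, so the (R) carbinol centre of 4 is carried over unchanged.

Step 4
Reactants: 7 (6R)-2-[(tert-butyldimethylsilyl)oxy]heptadec-3-yn-6-ol
Product: 8 (6R)-2-[(tert-butyldimethylsilyl)oxy]heptadec-3-yn-6-yl acetate (both C2 epimers)
Conditions: Ac2O, pyridine, DMAP (cat.), CH2Cl2, 0 to 20 °C
Reagents that add atoms: acetic anhydride, CC(=O)OC(C)=O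
Why: DMAP-catalysed acylation of the secondary alcohol installs the acetate of the target before any base-sensitive ynone or quinone exists, without touching the stereocentre.

Step 5
Reactants: 8 (6R)-2-[(tert-butyldimethylsilyl)oxy]heptadec-3-yn-6-yl acetate
Product: 9 (6R)-2-hydroxyheptadec-3-yn-6-yl acetate (both C2 epimers)
Conditions: HF·pyridine, THF, 0 to 20 °C
Reagents that add atoms: none
Why: Fluoride-mediated desilylation under weakly acidic conditions frees the propargylic alcohol while the acetate, which cannot migrate across the linear alkyne, stays in place.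

Step 6
Reactants: 9 (6R)-2-hydroxyheptadec-3-yn-6-yl acetate
Product: 10 (R)-2-oxoheptadec-3-yn-6-yl acetate
Conditions: Dess–Martin periodinane, CH2Cl2, 0 to 20 °C; filtration through silica
Reagents that add atoms: none
Why: Dess–Martin oxidation of the secondary propargylic alcohol under neutral conditions gives the conjugated ynone and erases the uncontrolled carbinol centre, and the absence of base avoids elimination of the acetate through the now acidic propargylic CH2 group.

Step 7
Reactants: 11 acetyl chloride; 12 1,1-dichloroethene
Product: 14 4,4-dichlorobut-3-en-2-one, via 4,4,4-trichlorobutan-2-one 13 (not isolated)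
Conditions: AlCl3, CH2Cl2, 0 to 20 °C; ice water; distillation
Reagents that add atoms: none
Why: Aliphatic Friedel–Crafts (Kondakov) acylation adds the acylium ion to the CH2 terminus of the alkene to give the trichloroketone, which loses HCl to the conjugated β,β-dichlorovinyl ketone.

Step 8
Reactants: 14 4,4-dichlorobut-3-en-2-one
Product: 15 4,4-dimethoxybut-3-en-2-one
Conditions: NaOMe (2.1 equiv), MeOH, −10 to 20 °C
Reagents that add atoms: sodium methoxide, [Na+].[O-]C
Why: Two successive addition–elimination reactions (nucleophilic vinylic substitution) of methoxide at the β-carbon replace both chlorides and stop at the push–pull stabilised ketene acetal.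

Step 9
Reactants: 15 4,4-dimethoxybut-3-en-2-one
Product: 16 1,1-dimethoxy-3-(trimethylsilyloxy)buta-1,3-diene
Conditions: TMSCl, Et3N, ZnCl2 (cat.), toluene, 40 °C; filtration; distillation
Reagents that add atoms: chlorotrimethylsilane, C[Si](C)(C)Cl
Why: Soft enolisation of the methyl ketone, whose CH3 group is the only enolisable position, and O-silylation (silyl enol ether formation) give the cross-conjugated 2-silyloxy diene.

Step 10
Reactants: 10 (R)-2-oxoheptadec-3-yn-6-yl acetate; 16 1,1-dimethoxy-3-(trimethylsilyloxy)buta-1,3-diene (3 equiv)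
Product: 19 (R)-1-(2-acetyl-5-hydroxy-3-methoxyphenyl)tridecan-2-yl acetate, via cyclohexadiene cycloadduct 17 (not isolated), via aryl trimethylsilyl ether 18 (not isolated)
Conditions: toluene, 110 °C, sealed tube, Ar; then HCl (0.5 M aq), THF, 20 °C
Reagents that add atoms: none
Why: The diene is strongly polarised by its ketene-acetal and silyl-enol-ether oxygens, so its CH2 terminus attacks the β-carbon of the ynone (C5–C6) while the acetal carbon bonds to the acetyl-bearing α-carbon (C1–C2) in a concerted but very asynchronous [4+2] cycloaddition, and a Michael addition followed by ring closure would lead to the same adduct 17. The closest established reaction type is the cycloaddition–aromatisation of silyloxy ketene-acetal dienes with alkynyl ketones or alkynoates, which gives mono-O-methylated resorcinols. The one new ring, the six-membered carbocycle, is closed by this intermolecular two-bond annulation of four diene carbons with two alkyne carbons, and it becomes benzenoid when 17 loses methanol by 1,4-elimination across C2 and C5, after which dilute acid cleaves the aryl silyl ether 18. No stereocentre is formed, and the (R) centre, separated from the alkyne by one CH2 group and carrying a thermally stable acetate, is not affected as long as the diene is amine-free. The only selectivity required is regiochemical and is fixed by the matched polarity of the two partners, which places the acetyl group between the methoxy group and the side chain and para to the new hydroxyl group; an excess of diene compensates for the lower dienophilicity of a β-alkyl ynone and for the diene consumed by the liberated methanol.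

Step 11
Reactants: 19 (R)-1-(2-acetyl-5-hydroxy-3-methoxyphenyl)tridecan-2-yl acetate
Product: 20 (R)-1-(2-acetoxy-5-hydroxy-3-methoxyphenyl)tridecan-2-yl acetate
Conditions: mCPBA (1.3 equiv), CH2Cl2, 0 to 20 °C, dark
Reagents that add atoms: 3-chloroperoxybenzoic acid (mCPBA), OOC(=O)c1cccc(Cl)c1
Why: Baeyer–Villiger oxidation (the peracid counterpart of the Dakin reaction) proceeds by migration of the electron-rich aryl group, para-hydroxylated and twisted out of conjugation with the ketone, in preference to methyl, turning the acetyl marker on C1 into an aryl acetate while the alkyl acetate and the stereocentre are inert to peracid.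

Step 12
Reactants: 20 (R)-1-(2-acetoxy-5-hydroxy-3-methoxyphenyl)tridecan-2-yl acetate
Product: 22 (R)-1-(5-methoxy-3,6-dioxocyclohexa-1,4-dien-1-yl)tridecan-2-yl acetate (CNP0137521.1), via hydroquinone 21 (not isolated)
Conditions: NH3 (7 M in MeOH), 0 to 20 °C, Ar; evaporation; then FeCl3 (aq), EtOAc, 20 °C
Reagents that add atoms: none
Why: Chemoselective aminolysis of the aryl ester, whose phenoxide leaving group is far better than the secondary alkoxide of the side-chain acetate, gives the air-sensitive hydroquinone, and classical FeCl3 oxidation of this hydroquinone gives the methoxy-p-benzoquinone after the volatile ammonia has been removed.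

Compound list
1 | (R)-epichlorohydrin, (R)-2-(chloromethyl)oxirane | ClC[C@H]1CO1 | starting material
2 | decylmagnesium bromide | CCCCCCCCCC[Mg]Br | starting material
3 | (R)-1-chlorotridecan-2-ol | CCCCCCCCCCC[C@H](CCl)O | intermediate (not isolated)
4 | (R)-2-undecyloxirane | CCCCCCCCCCC[C@@H]1CO1 | intermediate
5 | but-3-yn-2-ol (racemic) | CC(O)C#C | starting material
6 | tert-butyl(but-3-yn-2-yloxy)dimethylsilane (racemic) | C#CC(C)O[Si](C)(C)C(C)(C)C | intermediate
7 | (6R)-2-[(tert-butyldimethylsilyl)oxy]heptadec-3-yn-6-ol (both C2 epimers) | CCCCCCCCCCC[C@H](CC#CC(C)O[Si](C)(C)C(C)(C)C)O | intermediate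
8 | (6R)-2-[(tert-butyldimethylsilyl)oxy]heptadec-3-yn-6-yl acetate (both C2 epimers) | CCCCCCCCCCC[C@H](CC#CC(C)O[Si](C)(C)C(C)(C)C)OC(C)=O | intermediate
9 | (6R)-2-hydroxyheptadec-3-yn-6-yl acetate (both C2 epimers) | CCCCCCCCCCC[C@H](CC#CC(C)O)OC(C)=O | intermediate
10 | (R)-2-oxoheptadec-3-yn-6-yl acetate | CCCCCCCCCCC[C@H](CC#CC(C)=O)OC(C)=O | intermediate
11 | acetyl chloride | CC(Cl)=O | starting material
12 | 1,1-dichloroethene | C=C(Cl)Cl | starting material
13 | 4,4,4-trichlorobutan-2-one | CC(=O)CC(Cl)(Cl)Cl | intermediate (not isolated)
14 | 4,4-dichlorobut-3-en-2-one | CC(=O)C=C(Cl)Cl | intermediate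
15 | 4,4-dimethoxybut-3-en-2-one | CC(=O)C=C(OC)OC | intermediate
16 | 1,1-dimethoxy-3-(trimethylsilyloxy)buta-1,3-diene | C=C(O[Si](C)(C)C)C=C(OC)OC | intermediate
17 | (R)-1-[2-acetyl-3,3-dimethoxy-5-(trimethylsilyloxy)cyclohexa-1,4-dien-1-yl]tridecan-2-yl acetate | CCCCCCCCCCC[C@H](CC1=C(C(C)=O)C(OC)(OC)C=C(O[Si](C)(C)C)C1)OC(C)=O | intermediate (not isolated)
18 | (R)-1-[2-acetyl-3-methoxy-5-(trimethylsilyloxy)phenyl]tridecan-2-yl acetate | CCCCCCCCCCC[C@H](Cc1cc(O[Si](C)(C)C)cc(OC)c1C(C)=O)OC(C)=O | intermediate (not isolated)
19 | (R)-1-(2-acetyl-5-hydroxy-3-methoxyphenyl)tridecan-2-yl acetate | CCCCCCCCCCC[C@H](Cc1cc(O)cc(OC)c1C(C)=O)OC(C)=O | intermediate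
20 | (R)-1-(2-acetoxy-5-hydroxy-3-methoxyphenyl)tridecan-2-yl acetate | CCCCCCCCCCC[C@H](Cc1cc(O)cc(OC)c1OC(C)=O)OC(C)=O | intermediate
21 | (R)-1-(2,5-dihydroxy-3-methoxyphenyl)tridecan-2-yl acetate | CCCCCCCCCCC[C@H](Cc1cc(O)cc(OC)c1O)OC(C)=O | intermediate (not isolated)
22 | (R)-1-(5-methoxy-3,6-dioxocyclohexa-1,4-dien-1-yl)tridecan-2-yl acetate, CNP0137521.1 | CCCCCCCCCCC[C@H](CC1=CC(=O)C=C(OC)C1=O)OC(C)=O | target

Total step count: 12. Longest linear sequence: 8 steps (1, 3, 4, 5, 6, 10, 11, 12).

Steps most likely to fail

Step 10. The β-alkyl ynone may add so slowly that thermal decay of the ketene-acetal diene, and its desilylation by the methanol released on aromatisation, outpace ring formation. The fallback keeps the same two ring bonds but changes the diene and the way the ring becomes aromatic, setting out from 10 and returning at 19. Commercial 3-methoxycyclohex-2-en-1-one is enolised at C6 with LiN(i-Pr)2 and silylated with TMSCl (THF, −78 °C) to give 1-methoxy-3-(trimethylsilyloxy)cyclohexa-1,3-diene F1. Heating F1 with 10 (o-xylene, 150–170 °C, sealed tube) should give, with the same polarity-controlled regiochemistry, the bicyclo[2.2.2]octa-2,5-diene cycloadduct F2. This should extrude ethene by retro-Diels–Alder reaction (Alder–Rickert aromatisation) to the aryl silyl ether 18, and dilute acid then gives 19. This cyclic diene is thermally robust and releases no protic by-product.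

Step 11. The peracid may attack the free, electron-rich phenol ring (ring hydroxylation and further oxidation) faster than it adds to the doubly ortho-substituted ketone. The fallback runs the oxidation on a masked phenol, setting out from 19 and returning at 20. Silylation (TBSCl, imidazole, DMF, 20 °C) gives (R)-1-[2-acetyl-5-(tert-butyldimethylsilyloxy)-3-methoxyphenyl]tridecan-2-yl acetate F3. Baeyer–Villiger oxidation of F3 (mCPBA, CH2Cl2, catalytic CF3CO2H) should give (R)-1-[2-acetoxy-5-(tert-butyldimethylsilyloxy)-3-methoxyphenyl]tridecan-2-yl acetate F4. Selective cleavage of the phenolic silyl ether (KHF2, MeOH, 20 °C), which leaves both acetates alone, then gives 20.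

Step 12. The deacylation may not discriminate fully, so that the side-chain acetate is cleaved together with the hindered aryl acetate, or residual ammonia may add to the nascent methoxyquinone. The fallback gives up chemoselectivity and re-acetylates at the end, setting out from 20 and returning at 22. K2CO3 in degassed MeOH (20 °C, Ar) removes both acetates to give (R)-2-(2-hydroxytridecyl)-6-methoxybenzene-1,4-diol F5. Aqueous FeCl3 with EtOAc oxidises it to (R)-2-(2-hydroxytridecyl)-6-methoxycyclohexa-2,5-diene-1,4-dione F6. Acetylation of the secondary alcohol (Ac2O, pyridine, CH2Cl2, 0 °C, short reaction time) should then give 22.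

Further compounds
F1 | step 10 | 1-methoxy-3-(trimethylsilyloxy)cyclohexa-1,3-diene | COC1=CC(O[Si](C)(C)C)=CCC1
F2 | step 10 | (R)-1-[3-acetyl-4-methoxy-6-(trimethylsilyloxy)bicyclo[2.2.2]octa-2,5-dien-2-yl]tridecan-2-yl acetate (mixture of bridgehead diastereomers) | CCCCCCCCCCC[C@H](CC1=C(C(C)=O)C2(OC)CCC1C(O[Si](C)(C)C)=C2)OC(C)=O
F3 | step 11 | (R)-1-[2-acetyl-5-(tert-butyldimethylsilyloxy)-3-methoxyphenyl]tridecan-2-yl acetate | CCCCCCCCCCC[C@H](Cc1cc(O[Si](C)(C)C(C)(C)C)cc(OC)c1C(C)=O)OC(C)=O
F4 | step 11 | (R)-1-[2-acetoxy-5-(tert-butyldimethylsilyloxy)-3-methoxyphenyl]tridecan-2-yl acetate | CCCCCCCCCCC[C@H](Cc1cc(O[Si](C)(C)C(C)(C)C)cc(OC)c1OC(C)=O)OC(C)=O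
F5 | step 12 | (R)-2-(2-hydroxytridecyl)-6-methoxybenzene-1,4-diol | CCCCCCCCCCC[C@H](Cc1cc(O)cc(OC)c1O)O
F6 | step 12 | (R)-2-(2-hydroxytridecyl)-6-methoxycyclohexa-2,5-diene-1,4-dione | CCCCCCCCCCC[C@H](CC1=CC(=O)C=C(OC)C1=O)O
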